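**Plan**
1. Retrosynthetic cuts: the acetate; the C5=C6 double bond (from C5–SePh); the ring contraction (C1–C2 back to C15–C2), which leads to a macrocyclic six-membered α-ketol; the C15–O bond (re-aromatisation); then the cyclophane at C13–C14 and C5–C6, the oxolane C7–O bond and C10–C11.
2. Enabling feature: C1 of the cyclopentenone ring (C1–C5) is a tertiary carbinol carrying the exocyclic C15 ketone. This α-ketol is related by a 1,2-shift of ring carbon C2 to a six-membered ring (C15, C2, C3, C4, C5, C1) with the carbinol at C15 and the ketone at C1.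
3. Forward order: C10–C11 by reverse prenylation; oxolane ring; C5–C6 by aryllithium addition; 12-membered ring by B-alkyl Suzuki coupling at C13–C14; arene to para-quinol to 5-selanyl dione; six- to five-membered ring; C5=C6; acetate.
4. Stereochemistry: C10 from the chiral Ir catalyst; C7 from C10 (trans oxidative cyclisation); C14 and C15 from the open face of the cyclophane; C1 from C15 through the chelated suprafacial shift; C5=C6 geometry from the 12-membered ring.

Key step: step 16

Numbering (target numbering, kept for all intermediates): C1 (carbinol, OAc), C2=C3 (3-Me), C4 (ketone), C5=C6, C7 (Me, oxolane O), C8, C9, C10 (H, oxolane O), C11 (Me2), C12, C13, C14 (H, Me), C15 (ketone); in the arene and six-membered-ring intermediates the ring is C15–C2–C3–C4–C5–C1.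
Assumption: the nine-atom bridge of cyclophanes 20–22 cannot pass the inner C1 methoxy group, and the ring closure is taken to give the planar diastereomer that leads to 14R; the other planar sense would give the 14,15-bis-epimeric series, separable at 20.
Assumption: in step 2 the SEGPHOS antipode is the one that delivers the 4S alcohol.

**Step 1**
Reactants: 1 5-methoxy-2-methylphenol
Product: 2 4-methoxy-2-(methoxymethoxy)-1-methylbenzene
Conditions: NaH, MOMCl, THF, 0 °C to rt
Reagents that add atoms: chloromethyl methyl ether COCCl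
Why: O-alkylation of the sodium phenoxide (Williamson type) gives the acetal ether that later directs lithiation and is removed by mild acid.

**Step 2**
Reactants: 3 4-methylpent-4-en-1-ol; 4 3-methylbuta-1,2-diene
Product: 5 (4S)-3,3,7-trimethylocta-1,7-dien-4-ol
Conditions: [Ir(cod)Cl]2 (cat.), SEGPHOS (antipode giving 4S), 4-cyano-3-nitrobenzoic acid (cat.), Cs2CO3 (cat.), toluene, 60 °C, sealed tube
Reagents that add atoms: none
Why: iridium-catalysed transfer-hydrogenative carbonyl reverse prenylation (alcohol dehydrogenation, allene hydrometalation, addition of the 1,1-dimethylallyl–Ir species to the transient aldehyde through a closed chair) forms C10–C11 together with quaternary C11 and the C12=C13 vinyl group, and the chiral bisphosphine sets C10 (S).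

**Step 3**
Reactants: 5 (4S)-3,3,7-trimethylocta-1,7-dien-4-ol
Product: 6 [(2S,5S)-2-methyl-5-(2-methylbut-3-en-2-yl)oxolan-2-yl]methanol
Conditions: Co(modp)2 (cat.), O2 (1 atm), t-BuOOH (cat.), i-PrOH, 55 °C
Reagents that add atoms: dioxygen O=O
Why: the Mukaiyama aerobic oxidative cyclisation of a pent-4-enol is a 5-exo closure that engages only the C6=C7 alkene (the vinyl group would need a four-membered or 5-endo ring) and places the new CH2OH trans to the C10 substituent, which sets C7 (S) from C10.

**Step 4**
Reactants: 6 [(2S,5S)-2-methyl-5-(2-methylbut-3-en-2-yl)oxolan-2-yl]methanol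
Product: 7 (2S,5S)-2-methyl-5-(2-methylbut-3-en-2-yl)oxolane-2-carbaldehyde
Conditions: TEMPO (cat.), PhI(OAc)2, CH2Cl2, rt
Reagents that add atoms: none
Why: the nitroxyl-catalysed oxidation stops at the aldehyde, which has no α-hydrogen and cannot epimerise.

**Step 5**
Reactants: 2 4-methoxy-2-(methoxymethoxy)-1-methylbenzene; 7 (2S,5S)-2-methyl-5-(2-methylbut-3-en-2-yl)oxolane-2-carbaldehyde
Product: 11 S-methyl xanthate of the C6 aryl oxolanyl carbinol (both C6 epimers), via aryllithium 8 (not isolated), via lithium alkoxide 9 (not isolated), via lithium xanthate 10 (not isolated)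
Conditions: n-BuLi, THF, 0 °C; 7, −78 to 0 °C; CS2, rt; MeI
Reagents that add atoms: carbon disulfide S=C=S; iodomethane CI
Why: directed ortho-metalation takes place at the carbon flanked by OMe and OMOM (the future C5), the aryllithium adds to the non-enolisable aldehyde to form C5–C6, and the alkoxide is trapped in the same flask as the xanthate; the C6 configuration is of no consequence.

**Step 6**
Reactants: 11 S-methyl xanthate of the C6 aryl oxolanyl carbinol
Product: 12 (2S,5S)-2-{[6-methoxy-2-(methoxymethoxy)-3-methylphenyl]methyl}-2-methyl-5-(2-methylbut-3-en-2-yl)oxolane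
Conditions: Bu3SnH, AIBN (cat.), toluene, 110 °C
Reagents that add atoms: none
Why: Barton–McCombie deoxygenation through the benzylic radical gives the C6 methylene; the vinyl group sits trans across the oxolane and cannot be reached by the radical.

**Step 7**
Reactants: 12 (2S,5S)-2-{[6-methoxy-2-(methoxymethoxy)-3-methylphenyl]methyl}-2-methyl-5-(2-methylbut-3-en-2-yl)oxolane
Product: 13 (2S,5S)-2-{[3-bromo-2-methoxy-6-(methoxymethoxy)-5-methylphenyl]methyl}-2-methyl-5-(2-methylbut-3-en-2-yl)oxolane
Conditions: NBS, MeCN, 0 °C, dark
Reagents that add atoms: N-bromosuccinimide O=C1CCC(=O)N1Br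
Why: electrophilic aromatic bromination goes to C15, the only free position ortho/para to the two oxygens (C2–H is meta to both), and should be much faster than attack of NBS on the isolated alkene.

**Step 8**
Reactants: 13 (2S,5S)-2-{[3-bromo-2-methoxy-6-(methoxymethoxy)-5-methylphenyl]methyl}-2-methyl-5-(2-methylbut-3-en-2-yl)oxolane
Product: 16 C15 aryl methyl ketone (acetyl in place of bromine), via C15 aryllithium 14 (not isolated), via lithium hemiaminal adduct 15 (not isolated)
Conditions: n-BuLi, THF, −78 °C; MeC(O)N(OMe)Me, −78 to 0 °C; aq. work-up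
Reagents that add atoms: N-methoxy-N-methylacetamide CC(=O)N(C)OC
Why: bromine–lithium exchange followed by acylation with a Weinreb amide gives the methyl ketone (future C14 and its methyl) without over-addition, because the tetrahedral chelate survives until work-up.

**Step 9**
Reactants: 16 C15 aryl methyl ketone
Product: 18 1-arylvinyl triflate (C14 enol triflate), via potassium enolate 17 (not isolated)
Conditions: KHMDS, THF, −78 °C; PhNTf2, −78 to 0 °C; used directly
Reagents that add atoms: N-phenylbis(trifluoromethanesulfonimide) FC(F)(F)S(=O)(=O)N(c1ccccc1)S(=O)(=O)C(F)(F)F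
Why: kinetic enolisation of the methyl ketone and O-sulfonylation give the vinyl triflate that serves as the sp2 partner in the ring closure.

**Step 10**
Reactants: 18 1-arylvinyl triflate
Product: 20 (7S,10S)-14-methylidene cyclophane (12-membered ring), via C13 alkyl-9-BBN borane 19 (not isolated)
Conditions: 9-BBN, THF, rt; then slow addition to Pd(dppf)Cl2 (cat.), AsPh3, Cs2CO3, DMF/THF/H2O, 50 °C, high dilution
Reagents that add atoms: none
Why: chemoselective anti-Markovnikov hydroboration of the monosubstituted C12=C13 alkene followed by intramolecular B-alkyl Suzuki–Miyaura coupling with the vinyl triflate forms C13–C14 and closes the 12-membered ring, an established way to ansa and cyclophane macrocycles.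

**Step 11**
Reactants: 20 (7S,10S)-14-methylidene cyclophane
Product: 21 (7S,10S,14R)-14-methyl cyclophane (C1 OMe, C4 OMOM)
Conditions: H2 (1 atm), Pd/C, EtOAc, rt
Reagents that add atoms: none
Why: in this heterogeneous hydrogenation the bridge pulls C13 out of the arene plane, so the alkene stands across the ring and takes up hydrogen from the open C2–H edge; the new methyl group ends up on the C1 side and anti to the bridge, which is 14R for the planar sense assumed.

**Step 12**
Reactants: 21 (7S,10S,14R)-14-methyl cyclophane
Product: 22 (7S,10S,14R)-cyclophane phenol (C4 OH, C1 OMe)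
Conditions: HCl (cat.), MeOH, 40 °C
Reagents that add atoms: none
Why: acid-catalysed acetal exchange removes the MOM group and frees the C4 phenol, while the aryl methyl ether and the oxolane are inert.

**Step 13**
Reactants: 22 (7S,10S,14R)-cyclophane phenol
Product: 23 (7S,10S,14R,15S)-15-hydroxy-1-methoxy para-quinol
Conditions: PhI(OAc)2, MeCN/H2O, 0 °C
Reagents that add atoms: water O
Why: iodine(III)-mediated oxidative dearomatisation of a para-alkylphenol in the presence of water gives the para-quinol; only the C4 oxygen can be oxidised (C1 is still a methyl ether), water enters at the para carbon C15, and it comes from the face opposite the bridge, which sets C15 (S).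

**Step 14**
Reactants: 23 (7S,10S,14R,15S)-15-hydroxy-1-methoxy para-quinol
Product: 24 (7S,10S,14R,15S)-1,15-dihydroxy para-quinol (C1 enol of the 1,4-dione)
Conditions: 1 M HCl, THF, rt
Reagents that add atoms: water O
Why: the 3-methoxy enone is a vinylogous ester and is hydrolysed by dilute acid through conjugate addition of water and loss of methanol, freeing the enolised dione.

**Step 15**
Reactants: 24 (7S,10S,14R,15S)-1,15-dihydroxy para-quinol
Product: 25 (7S,10S,14R,15S)-15-hydroxy-5-(phenylselanyl) 1,4-dione
Conditions: PhSeCl, pyridine, CH2Cl2, 0 °C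
Reagents that add atoms: benzeneselenenyl chloride Cl[Se]c1ccccc1
Why: α-selenenylation of the enolised 2-alkyl-1,3-dione occurs at C5, the only nucleophilic carbon, from the face away from the bridge; it blocks enolisation, so that C1 becomes a true ketone next to the C15 carbinol, and installs the leaving group for the later C5=C6 bond.

**Step 16**
Reactants: 25 (7S,10S,14R,15S)-15-hydroxy-5-(phenylselanyl) 1,4-dione
Product: 26 ring-contracted ketol (1-hydroxy-5-(phenylselanyl)cyclopent-2-en-4-one with exocyclic C15 ketone)
Conditions: Mg(OTf)2, i-Pr2NEt, MeCN, 0 °C to rt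
Reagents that add atoms: none
Why: Proposed new method: Mg(II) binds the C15 alkoxide and the C1 carbonyl oxygen in a five-membered chelate, the alkoxide pushes, and the ring bond C15–C2 migrates suprafacially to C1, so that C1–C2 forms as C15–C2 breaks and C15 becomes the exocyclic ketone; the closest known reaction is the base- or Mg(II)-mediated α-ketol (acyloin) ring contraction of 6-hydroxycyclohexadienones, as in the isomerisation of hop α-acids to iso-α-acids. The cyclopentenone (C1–C5) therefore arises by a 1,2-shift that contracts the six-membered ring (C15, C2, C3, C4, C5, C1), not by a cyclisation, and the 12-membered ring through C15, C1 and C5 is untouched. C1 is the only new stereocentre and is controlled by the C15 carbinol: in the chelate the C15–O bond lies in the plane of the C1 carbonyl, and C2 can only reach the carbonyl face on which it already sits, opposite to C14. The step needs migration of the sp2 carbon C2 rather than the alkyl carbon C14, and an equilibrium on the product side. The higher migratory aptitude of the alkenyl carbon should secure the first; the C5 selanyl group is there for the second, because it keeps C1 a non-enolisable ketone (the parent enol is a vinylogous acid and would be a sink) and makes the starting material an α,α-disubstituted β-diketone whose dipole repulsion is relieved on contraction. The hindered amine should neither attack selenium nor soft-enolise the new C15 ketone towards C14.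

**Step 17**
Reactants: 26 ring-contracted ketol
Product: 28 1-O-deacetyl target (1S,5E,7S,10S,14R), via selenoxide 27 (not isolated)
Conditions: mCPBA, CH2Cl2, −78 °C; pyridine, −78 to 0 °C
Reagents that add atoms: none
Why: chemoselective oxidation at selenium and syn-elimination of the selenoxide can only take a C6 hydrogen (C1 and C4 carry none), giving the exocyclic enone; the geometry with C7 cis to C1 is the one the 12-membered ring allows.

**Step 18**
Reactants: 28 1-O-deacetyl target
Product: 29 CNP0144863.1
Conditions: Ac2O, DMAP, Et3N, CH2Cl2, rt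
Reagents that add atoms: acetic anhydride CC(=O)OC(C)=O
Why: DMAP-catalysed acylation of the tertiary alcohol gives the acetate; no alkoxide is generated, so the ketol cannot shift back and C14 is not enolised.

**Compound list**
1 | 5-methoxy-2-methylphenol | COc1ccc(C)c(O)c1 | starting material
2 | 4-methoxy-2-(methoxymethoxy)-1-methylbenzene | COCOc1cc(OC)ccc1C | intermediate
3 | 4-methylpent-4-en-1-ol | CC(=C)CCCO | starting material
4 | 3-methylbuta-1,2-diene | CC(C)=C=C | starting material
5 | (4S)-3,3,7-trimethylocta-1,7-dien-4-ol | C=C(C)CC[C@H](O)C(C)(C)C=C | intermediate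
6 | [(2S,5S)-2-methyl-5-(2-methylbut-3-en-2-yl)oxolan-2-yl]methanol | OC[C@]1(C)CC[C@H](O1)C(C)(C)C=C | intermediate
7 | (2S,5S)-2-methyl-5-(2-methylbut-3-en-2-yl)oxolane-2-carbaldehyde | O=C[C@]1(C)CC[C@H](O1)C(C)(C)C=C | intermediate
8 | [6-methoxy-2-(methoxymethoxy)-3-methylphenyl]lithium (not isolated) | [Li]c1c(OC)ccc(C)c1OCOC | intermediate
9 | lithium [6-methoxy-2-(methoxymethoxy)-3-methylphenyl][(2S,5S)-2-methyl-5-(2-methylbut-3-en-2-yl)oxolan-2-yl]methanolate, both C6 epimers (not isolated) | COCOc1c(C)ccc(OC)c1C(O[Li])[C@]1(C)CC[C@H](O1)C(C)(C)C=C | intermediate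
10 | lithium O-alkyl carbonodithioate of 9, both C6 epimers (not isolated) | COCOc1c(C)ccc(OC)c1C(OC(=S)S[Li])[C@]1(C)CC[C@H](O1)C(C)(C)C=C | intermediate
11 | O-{[6-methoxy-2-(methoxymethoxy)-3-methylphenyl][(2S,5S)-2-methyl-5-(2-methylbut-3-en-2-yl)oxolan-2-yl]methyl} S-methyl carbonodithioate, both C6 epimers | COCOc1c(C)ccc(OC)c1C(OC(=S)SC)[C@]1(C)CC[C@H](O1)C(C)(C)C=C | intermediate
12 | (2S,5S)-2-{[6-methoxy-2-(methoxymethoxy)-3-methylphenyl]methyl}-2-methyl-5-(2-methylbut-3-en-2-yl)oxolane | COCOc1c(C)ccc(OC)c1C[C@]1(C)CC[C@H](O1)C(C)(C)C=C | intermediate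
13 | (2S,5S)-2-{[3-bromo-2-methoxy-6-(methoxymethoxy)-5-methylphenyl]methyl}-2-methyl-5-(2-methylbut-3-en-2-yl)oxolane | COCOc1c(C)cc(Br)c(OC)c1C[C@]1(C)CC[C@H](O1)C(C)(C)C=C | intermediate
14 | C15 aryllithium from 13 (not isolated) | COCOc1c(C)cc([Li])c(OC)c1C[C@]1(C)CC[C@H](O1)C(C)(C)C=C | intermediate
15 | lithium N-methoxy-N-methyl hemiaminal adduct of 14 (not isolated) | COCOc1c(C)cc(C(C)(O[Li])N(C)OC)c(OC)c1C[C@]1(C)CC[C@H](O1)C(C)(C)C=C | intermediate
16 | 1-[2-methoxy-4-(methoxymethoxy)-5-methyl-3-{[(2S,5S)-2-methyl-5-(2-methylbut-3-en-2-yl)oxolan-2-yl]methyl}phenyl]ethan-1-one | COCOc1c(C)cc(C(C)=O)c(OC)c1C[C@]1(C)CC[C@H](O1)C(C)(C)C=C | intermediate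
17 | potassium enolate of 16 (not isolated) | COCOc1c(C)cc(C(=C)O[K])c(OC)c1C[C@]1(C)CC[C@H](O1)C(C)(C)C=C | intermediate
18 | 1-[2-methoxy-4-(methoxymethoxy)-5-methyl-3-{[(2S,5S)-2-methyl-5-(2-methylbut-3-en-2-yl)oxolan-2-yl]methyl}phenyl]ethenyl trifluoromethanesulfonate | COCOc1c(C)cc(C(=C)OS(=O)(=O)C(F)(F)F)c(OC)c1C[C@]1(C)CC[C@H](O1)C(C)(C)C=C | intermediate
19 | 18 with the vinyl group hydroborated: C12H2–C13H2–(9-borabicyclo[3.3.1]nonan-9-yl) (not isolated) | COCOc1c(C)cc(C(=C)OS(=O)(=O)C(F)(F)F)c(OC)c1C[C@]1(C)CC[C@H](O1)C(C)(C)CCB1C2CCCC1CCC2 | intermediate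
20 | (7S,10S)-cyclophane: benzene ring C15, C2(H), C3(Me), C4(OMOM), C5, C1(OMe), bridged from C5 to C15 by C6H2–C7(Me)–C8H2–C9H2–C10H–C11Me2–C12H2–C13H2–C14(=CH2), oxolane oxygen between C7 and C10 | COc1c2cc(C)c(OCOC)c1C[C@]1(C)CC[C@H](O1)C(C)(C)CCC2=C | intermediate
21 | (7S,10S,14R)-cyclophane as 20 with C14 carrying H and methyl | COc1c2cc(C)c(OCOC)c1C[C@]1(C)CC[C@H](O1)C(C)(C)CC[C@H]2C | intermediate
22 | (7S,10S,14R)-cyclophane phenol: as 21 with free C4 OH | COc1c2cc(C)c(O)c1C[C@]1(C)CC[C@H](O1)C(C)(C)CC[C@H]2C | intermediate
23 | (7S,10S,14R,15S)-15-hydroxy-1-methoxy para-quinol: ring C15(OH)–C2H=C3(Me)–C4(=O)–C5=C1(OMe), bridge as in 21 | O[C@@]12C=C(C)C(=O)C(=C1OC)C[C@]1(C)CC[C@H](O1)C(C)(C)CC[C@H]2C | intermediate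
24 | (7S,10S,14R,15S)-1,15-dihydroxy para-quinol (C1 enol of the 15-hydroxy 1,4-dione) | O[C@@]12C=C(C)C(=O)C(=C1O)C[C@]1(C)CC[C@H](O1)C(C)(C)CC[C@H]2C | intermediate
25 | (7S,10S,14R,15S)-15-hydroxy-5-(phenylselanyl) 1,4-dione: ring C15(OH)–C2H=C3(Me)–C4(=O)–C5(SePh)(C6)–C1(=O); C5 not assigned, Se expected anti to the bridge | O[C@@]12C=C(C)C(=O)C([Se]c3ccccc3)(C1=O)C[C@]1(C)CC[C@H](O1)C(C)(C)CC[C@H]2C | intermediate
26 | ring-contracted ketol: cyclopentenone C1(OH)–C2H=C3(Me)–C4(=O)–C5(SePh)(C6) with exocyclic C15 ketone on C1; 7S,10S,14R, C1 arranged as in the target (formally 1R because of Se), C5 not assigned | O[C@@]12C=C(C)C(=O)C1([Se]c3ccccc3)C[C@]1(C)CC[C@H](O1)C(C)(C)CC[C@@H](C)C2=O | intermediate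
27 | selenoxide of 26 (not isolated) | O[C@@]12C=C(C)C(=O)C1([Se](=O)c3ccccc3)C[C@]1(C)CC[C@H](O1)C(C)(C)CC[C@@H](C)C2=O | intermediate
28 | 1-O-deacetyl target (1S,5E,7S,10S,14R) | O[C@@]12C=C(C)C(=O)/C1=C/[C@]1(C)CC[C@H](O1)C(C)(C)CC[C@@H](C)C2=O | intermediate
29 | CNP0144863.1 (1S,5E,7S,10S,14R) | CC(=O)O[C@@]12C=C(C)C(=O)/C1=C/[C@]1(C)CC[C@H](O1)C(C)(C)CC[C@@H](C)C2=O | target

**Totals**
Total step count: 18. Longest linear sequence: 17 steps (steps 2–18 from 3 and 4; step 1 is a one-step side branch).

**Steps most likely to fail**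

1. Step 16 (ketol contraction). The equilibrium may stay on the side of the six-membered dione, the alkyl carbon C14 may migrate in place of C2, or selenium may be transferred to a nucleophile before the shift. The fallback uses known reactions and replaces the reversible shift by a sulfonate-driven, irreversible one. From 25, oxidation at selenium and syn-elimination first give the C5=C6 alkylidene dione F1. Luche reduction then takes the C1 carbonyl, the more electrophilic one next to the C15 hydroxyl, to the 1,15-diol F2. The secondary allylic hydroxyl is mesylated to the C1 methanesulfonate F3, and Et3Al triggers the semipinacol shift of the alkenyl carbon C2 from C15 to C1 with loss of mesylate, giving the ring-contracted C1–H ketone F4. Deprotonation at C1 with KHMDS and hydroxylation of the dienolate with 2-(phenylsulfonyl)-3-phenyloxaziridine, on the face away from the bridge, installs the C1 hydroxyl and rejoins the route at 28.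

2. Step 10 (ring closure). Protodeboronation or β-hydride elimination of the alkyl partner, or oligomerisation, may outrun transmetalation to the hindered 1-arylvinyl–palladium species. In the fallback, 18 is cyclised without hydroboration by an intramolecular Heck reaction (Pd(OAc)2, P(o-tol)3, Ag2CO3, MeCN, high dilution). The vinylpalladium adds to the terminal carbon C13 of the vinyl group and β-hydride elimination gives the macrocyclic 12E,14-methylidene diene F5. Hydrogenation of both double bonds under the conditions of step 11 rejoins the route at 21.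

3. Step 13 (dearomatisation). Attack of water at the ortho carbon C5, further oxidation of the electron-rich ring by iodine(III), or approach of water from the bridge face would erode the yield or the C15 configuration. In the fallback, 22 is treated with singlet oxygen generated in the flask from Oxone/NaHCO3 in aqueous MeCN; this small, uncharged oxidant adds para to the phenol oxygen, again anti to the bridge, and gives the C15 hydroperoxide F6. Reduction with dimethyl sulfide gives 23.

**Further compounds**
F1 | step 16 | (7S,10S,14R,15S)-15-hydroxy 1,4-dione with exocyclic C5=C6 (C7 cis to C1) | O[C@@]12C=C(C)C(=O)/C(C1=O)=C/[C@]1(C)CC[C@H](O1)C(C)(C)CC[C@H]2C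
F2 | step 16 | 1,15-diol from reduction of the C1 carbonyl of F1 (C1 not assigned) | O[C@@]12C=C(C)C(=O)/C(C1O)=C/[C@]1(C)CC[C@H](O1)C(C)(C)CC[C@H]2C
F3 | step 16 | C1 methanesulfonate of F2 | O[C@@]12C=C(C)C(=O)/C(C1OS(C)(=O)=O)=C/[C@]1(C)CC[C@H](O1)C(C)(C)CC[C@H]2C
F4 | step 16 | ring-contracted C1–H ketone, the 1-deoxy analogue of 28 (C1 not assigned) | C12C=C(C)C(=O)/C1=C/[C@]1(C)CC[C@H](O1)C(C)(C)CC[C@@H](C)C2=O
F5 | step 10 | (7S,10S)-cyclophane diene: as 20 with an additional 12E double bond | COc1c2cc(C)c(OCOC)c1C[C@]1(C)CC[C@H](O1)C(C)(C)/C=C/C2=C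
F6 | step 13 | (7S,10S,14R,15S)-15-hydroperoxy analogue of 23 | OO[C@@]12C=C(C)C(=O)C(=C1OC)C[C@]1(C)CC[C@H](O1)C(C)(C)CC[C@H]2C
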